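The slowness of these flasks was what I measured first, as a pace: the natural log of charged over remaining substrate at the last reading, divided by its time.

in all of them: gas phase 0.74 mM (held); impurity 13 µM

| charge | substrate | free catalyst | remark | time |
|---|---|---|---|---|
| birch | 0.020 M | 90 µM | run made earlier |  |
| alder | 0.020 M | 140 µM | run made earlier |  |
| elm | 0.030 M | 64 µM | run made earlier |  |
| flask | 0.020 M | 64 µM |  | 3.0 h |

- birch (time / min: target / %, substrate / %): 25.0: 16.1, 84.3; 50.0: 29.2, 71.0; 80.0: 41.8, 58.7; 120: 55.0, 46.3
- alder (time / min: target / %, substrate / %): 15.0: 15.2, 84.4; 40.0: 35.8, 62.7; 80.0: 58.7, 41.7; 120: 72.1, 26.8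
- elm (time / min: target / %, substrate / %): 8.00: 2.9, 96.0; 20.0: 9.6, 92.2; 50.0: 19.9, 80.6; 120: 40.1, 60.0

(each reading ± 0.5 percentage points)

- the analysis behind the earlier runs scatters by 0.5 percentage points, standard deviation
- at the start none of the gas phase is in solution

* the target standing at 3.0 h, as a percentage of the substrate charged
* concentration of dissolved gas in solution at 20 min, in percent of saturation
* the change that raises the amount of target at 3.0 h, in percent of the substrate charged most ("none" if none brings more than 2 percentage points) (eta / delta / gamma / none)
* amount of target at 3.0 h, in percent of the substrate charged, after eta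

- eta: doubling the amount of free catalyst, all else as stated
- delta: doubling the saturation concentration of gas phase, all else as stated
- gamma: doubling the transfer coefficient of the gas phase, all else as stated

I called the charge of free catalyst less the charge of impurity the working catalyst, and set up each run beside it:

- birch: charged 90 µM, working 77.0 µM, pace 0.385 h⁻¹, pace per working catalyst 1.39 M⁻¹ s⁻¹
- alder: charged 140 µM, working 127 µM, pace 0.658 h⁻¹, pace per working catalyst 1.44 M⁻¹ s⁻¹
- elm: charged 64 µM, working 51.0 µM, pace 0.255 h⁻¹, pace per working catalyst 1.39 M⁻¹ s⁻¹

Reading birch against alder, the charge rose by a factor of 1.56 but the pace rose by 1.71, more than in proportion, so I took the impurity's small charge as a correction to the catalyst. The elm row had more substrate, yet its last column stayed close to birch's, so I treated the substrate as pseudo-first-order at held gas.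

For the flask I had 51.0 µM working. Birch's constant gave an exponent of 0.765 and 53.5% of target. Doubling the catalyst charge gave 115 µM working, 2.25 times as much, and 82.2% of target. Even a pace doubled by the gas gave me 78.3%.

The forecast gave 53.5% (51% to 56%), dissolved gas at 93% of saturation (80% to 99%), and eta as the best change with 81.5% (77% to 85%), judging that “gas transfer is fast”. My figure for that change stood a little higher.

The flask gave 53.3% of target and dissolved gas at 99.1% of saturation, and eta won with 82.7%, a gain of 29 percentage points against 26 points for delta.

    free catalyst + impurity → spent catalyst A (k = 9180 M⁻¹ s⁻¹)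
    substrate + free catalyst → spent catalyst B (k = 0.00137 M⁻¹ s⁻¹)
    substrate + dissolved gas + free catalyst → free catalyst + target (k = 2110 M⁻² s⁻¹)
    gas phase ⇌ dissolved gas, rate k4*(csat - [dissolved gas]) (kL = 0.218 s⁻¹)

In the flask, whose charge less impurity was 51.0 µM, the half-life of free catalyst by the step to spent catalyst B was 9.4 h at 1.05 h, longer than the run of 3.0 h. At 3.00 h free catalyst still stood at 65.0% of its charge, beside 20.3% spent catalyst A and 14.7% spent catalyst B. For the neighbour flask charged with 2.6 × 10⁻⁵ M, the charge less impurity was 13.0 µM, half of its charge, and birch's constant put its target at 17.7%; it stood at 17.4%.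

Readings and results are calculated with made-up constants; the scatter is artificial.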